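**Retrosynthetic overview**
1. Target 17 ⇐ DIBAL-H reduction of (E)-enoate 16 ⇐ Wittig reaction of lactol 6 (decalin half; its aldehyde carbon becomes the olefinic CH) with the α-branched stabilised ylide 14 (cyclohexane half), which sets the alkene geometry.
2. Lactol 6 ⇐ (+)-ambreinolide 5 ⇐ key step: catalytic asymmetric, proton-initiated tricyclisation of acyclic (4E,8E)-farnesylacetic acid 4, closing rings A and B and the δ-lactone and setting four stereocentres in one operation ⇐ farnesyl bromide 1 + acetic acid 2.
3. Ylide 14 ⇐ iodide 11 ⇐ acid 9 ⇐ (S)-γ-dihydroionone 8 ⇐ enzymatic monocyclisation of (E)-geranylacetone 7.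
4. Ring order: decalin rings A/B together with the temporary lactone ring (step 2); the methylenecyclohexane ring separately (step 4); the lactone ring is opened again in steps 3 and 8.

Assumption: 1 and 7 are used as the pure E isomers (sold as such, or purified from the cheaper E/Z grades), and the target alkene is taken as drawn in the SMILES, with CH2OH trans to the decalin-bearing chain (3E by CIP).

**Step 1**
Reactants: 1 (2E,6E)-farnesyl bromide; 2 acetic acid
Product: 4 (4E,8E)-5,9,13-trimethyltetradeca-4,8,12-trienoic acid (farnesylacetic acid), via dilithioacetate 3 (not isolated)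
Conditions: LDA (2.1 equiv), THF–HMPA, 0 → 40 °C; then 1, 0 °C → rt; aq HCl
Reagents that add atoms: none
Why: α-Alkylation of the carboxylic acid dianion by SN2 at the primary allylic bromide; both E-alkenes are carried through unchanged.

**Step 2**
Reactants: 4 farnesylacetic acid
Product: 5 (+)-ambreinolide
Conditions: confined chiral imidodiphosphorimidate Brønsted acid (IDPi, 3 mol %; the enantiomer that leads to the 5S,10S series), perfluoro-tert-butanol, −20 °C → rt; recrystallise
Reagents that add atoms: none
Why: Proposed new method: the confined chiral acid protonates the terminal Me2C=CH unit on one face inside its chiral anion pocket, and the (4E,8E)-triene then closes in a chair–chair, all-anti (Stork–Eschenmoser) cation–olefin cascade that the carboxyl oxygen ends at C8, which fixes C5 (S), C10 (S), C9 (R) and C8 (R, equatorial C–O, trans-fused lactone) in one event; the closest known reactions are the IDPi-catalysed asymmetric polyene cyclisation of homofarnesol to ambrox (hydroxyl-terminated) and the classical acid-mediated cyclisation of farnesylacetic acid to racemic ambreinolide.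

**Step 3**
Reactants: 5 (+)-ambreinolide
Product: 6 ambreinolide lactol (both C3 epimers)
Conditions: DIBAL-H (1.1 equiv), CH2Cl2, −78 °C; Rochelle salt
Reagents that add atoms: none
Why: Partial lactone reduction with DIBAL-H stops at the aluminium hemiacetal at −78 °C and gives the lactol on work-up; no decalin stereocentre is touched and the new hemiacetal centre is of no consequence.

**Step 4**
Reactants: 7 (E)-geranylacetone
Product: 8 (S)-γ-dihydroionone
Conditions: engineered squalene–hopene cyclase (variant selected for deprotonation-terminated monocyclisation, E. coli whole cells), citrate buffer pH 6, SDS, 30 °C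
Reagents that add atoms: none
Why: Enzymatic asymmetric cation–olefin monocyclisation (squalene–hopene cyclase type): the active-site acid protonates the terminal alkene of the chair-folded (E)-substrate, ring closure sets the single stereocentre as (S), and the engineered pocket removes a proton from the C-methyl group so that the exocyclic alkene forms instead of the bicyclic enol ether.

**Step 5**
Reactants: 8 (S)-γ-dihydroionone
Product: 9 3-[(1S)-2,2-dimethyl-6-methylidenecyclohexyl]propanoic acid
Conditions: aq NaOCl (3.5 equiv), NaOH, dioxane, 0 °C → rt; Na2SO3; HCl to pH 3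
Reagents that add atoms: sodium hydroxide, [Na+].[OH-]
Why: Haloform reaction: exhaustive chlorination of the CH3 group and hydroxide cleavage of the CCl3 ketone give the carboxylate; at pH > 12 hypochlorite leaves the 1,1-disubstituted alkene alone, and the stereocentre (γ to the carbonyl) cannot epimerise.

**Step 6**
Reactants: 9 the propanoic acid
Product: 11 (2S)-2-(2-iodoethyl)-1,1-dimethyl-3-methylidenecyclohexane, via Barton ester 10 (not isolated)
Conditions: N-hydroxypyridine-2-thione, DCC, DMAP (cat.), CH2Cl2, 0 °C, dark; then CHI3, hν (W lamp), rt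
Reagents that add atoms: iodoform, IC(I)I
Why: Barton decarboxylative iodination: light cleaves the N–O bond of the thiohydroxamate ester, CO2 is lost, and the primary alkyl radical takes iodine from iodoform faster than it can add to the hindered exocyclic alkene; the stereocentre is not involved.

**Step 7**
Reactants: 11 the iodide; 12 ethyl (triphenylphosphoranylidene)acetate
Product: 14 ethyl 4-[(1S)-2,2-dimethyl-6-methylidenecyclohexyl]-2-(triphenylphosphoranylidene)butanoate, via phosphonium iodide 13 (not isolated)
Conditions: 12 (1.2 equiv), EtOAc, reflux, 36 h; then 1 M aq NaOH, CH2Cl2, rt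
Reagents that add atoms: none
Why: SN2 C-alkylation of the stabilised phosphorus ylide by the primary iodide gives the phosphonium salt, which aqueous hydroxide deprotonates to the α-branched stabilised ylide.

**Step 8**
Reactants: 14 the α-branched ylide; 6 ambreinolide lactol
Product: 16 ethyl (2E)-2-{2-[(1S)-2,2-dimethyl-6-methylidenecyclohexyl]ethyl}-5-[(1R,2R,4aS,8aS)-2-hydroxy-2,5,5,8a-tetramethyldecahydronaphthalen-1-yl]pent-2-enoate, via hydroxy aldehyde 15 (not isolated)
Conditions: toluene, PhCO2H (cat.), 100 °C, 24 h
Reagents that add atoms: none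
Why: Wittig olefination of a lactol through its open hydroxy-aldehyde tautomer with an ester-stabilised α-branched ylide; such ylides are strongly E-selective (ester trans to the aldehyde-derived chain), which is the required geometry, and the neutral conditions leave the tertiary alcohol and the exocyclic alkene untouched.

**Step 9**
Reactants: 16 the hydroxy enoate
Product: 17 the target
Conditions: DIBAL-H (3.5 equiv), CH2Cl2, −78 → 0 °C; Rochelle salt
Reagents that add atoms: none
Why: DIBAL-H 1,2-reduction of the α,β-unsaturated ester to the allylic alcohol; the alkene geometry, the exocyclic alkene and all five stereocentres are unaffected.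

**Compound list**
1 | (2E,6E)-farnesyl bromide, (2E,6E)-1-bromo-3,7,11-trimethyldodeca-2,6,10-triene | CC(C)=CCC/C(C)=C/CC/C(C)=C/CBr | starting material
2 | acetic acid | CC(=O)O | starting material
3 | dilithioacetate (dianion of acetic acid, LiCH2CO2Li) | [Li]CC(=O)O[Li] | intermediate
4 | (4E,8E)-5,9,13-trimethyltetradeca-4,8,12-trienoic acid (farnesylacetic acid) | CC(C)=CCC/C(C)=C/CC/C(C)=C/CCC(=O)O | intermediate
5 | (+)-ambreinolide, (4aR,6aS,10aS,10bR)-4a,7,7,10a-tetramethyldodecahydro-3H-benzo[f]chromen-3-one (trans-decalin, trans-fused δ-lactone) | O=C1CC[C@@H]2[C@@]3(C)CCCC(C)(C)[C@@H]3CC[C@@]2(C)O1 | intermediate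
6 | ambreinolide lactol, (4aR,6aS,10aS,10bR)-4a,7,7,10a-tetramethyldodecahydro-1H-benzo[f]chromen-3-ol (both C3 epimers) | OC1CC[C@@H]2[C@@]3(C)CCCC(C)(C)[C@@H]3CC[C@@]2(C)O1 | intermediate
7 | (E)-geranylacetone, (5E)-6,10-dimethylundeca-5,9-dien-2-one | CC(C)=CCC/C(C)=C/CCC(C)=O | starting material
8 | (S)-γ-dihydroionone, 4-[(1S)-2,2-dimethyl-6-methylidenecyclohexyl]butan-2-one | C=C1CCCC(C)(C)[C@@H]1CCC(C)=O | intermediate
9 | 3-[(1S)-2,2-dimethyl-6-methylidenecyclohexyl]propanoic acid | C=C1CCCC(C)(C)[C@@H]1CCC(=O)O | intermediate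
10 | Barton ester of 9, 2-thioxopyridin-1(2H)-yl 3-[(1S)-2,2-dimethyl-6-methylidenecyclohexyl]propanoate | C=C1CCCC(C)(C)[C@@H]1CCC(=O)ON1C=CC=CC1=S | intermediate
11 | (2S)-2-(2-iodoethyl)-1,1-dimethyl-3-methylidenecyclohexane | C=C1CCCC(C)(C)[C@@H]1CCI | intermediate
12 | ethyl (triphenylphosphoranylidene)acetate, Ph3P=CHCO2Et | CCOC(=O)C=P(c1ccccc1)(c1ccccc1)c1ccccc1 | starting material
13 | {4-[(1S)-2,2-dimethyl-6-methylidenecyclohexyl]-1-ethoxy-1-oxobutan-2-yl}triphenylphosphonium iodide | C=C1CCCC(C)(C)[C@@H]1CCC(C(=O)OCC)[P+](c1ccccc1)(c1ccccc1)c1ccccc1.[I-] | intermediate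
14 | ethyl 4-[(1S)-2,2-dimethyl-6-methylidenecyclohexyl]-2-(triphenylphosphoranylidene)butanoate | C=C1CCCC(C)(C)[C@@H]1CCC(C(=O)OCC)=P(c1ccccc1)(c1ccccc1)c1ccccc1 | intermediate
15 | 3-[(1R,2R,4aS,8aS)-2-hydroxy-2,5,5,8a-tetramethyldecahydronaphthalen-1-yl]propanal (open tautomer of 6) | O=CCC[C@@H]1[C@@]2(C)CCCC(C)(C)[C@@H]2CC[C@@]1(C)O | intermediate
16 | ethyl (2E)-2-{2-[(1S)-2,2-dimethyl-6-methylidenecyclohexyl]ethyl}-5-[(1R,2R,4aS,8aS)-2-hydroxy-2,5,5,8a-tetramethyldecahydronaphthalen-1-yl]pent-2-enoate | C=C1CCCC(C)(C)[C@@H]1CC/C(=C\CC[C@@H]1[C@@]2(C)CCCC(C)(C)[C@@H]2CC[C@@]1(C)O)C(=O)OCC | intermediate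
17 | (1R,2R,4aS,8aS)-1-[(3E)-6-[(1S)-2,2-dimethyl-6-methylidenecyclohexyl]-4-(hydroxymethyl)hex-3-en-1-yl]-2,5,5,8a-tetramethyldecahydronaphthalen-2-ol | C=C1CCCC(C)(C)[C@@H]1CC/C(=C\CC[C@@H]1[C@@]2(C)CCCC(C)(C)[C@@H]2CC[C@@]1(C)O)CO | target

**Step count**
Total: 9 steps. Longest linear sequence: 6 steps (steps 4–9, from 7); the decalin branch is 5 steps (1, 2, 3, 8, 9).

**Three steps most likely to fail, and fallbacks**

Step 2 (key tricyclisation). The carboxylic acid may end the cascade poorly, giving low conversion, some cis-lactone or low ee. The fallback sets out from 4. Reduce 4 with LiAlH4 (THF, 0 °C) to (4E,8E)-5,9,13-trimethyltetradeca-4,8,12-trien-1-ol F1. Cyclise it with the same chiral acid in the hydroxyl-terminated mode, which is the established mode for homofarnesol to ambrox, to the tricyclic ether 8α,13-epoxy-14,15,16-trinorlabdane F2. Oxidise the OCH2 group of F2 with RuCl3 (cat.)/NaIO4 in CCl4–MeCN–H2O; the other ether carbon is quaternary, so only the lactone can form. The sequence comes back to the route at 5.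

Step 4 (enzymatic γ-selective monocyclisation). A suitable cyclase variant may not be at hand, or conversion may stall. The fallback sets out from 7. Cyclise 7 with the chiral Brønsted acid of step 2 in its normal oxygen-terminated mode, which closes the carbocycle and the dihydropyran ring together, to (4aS,8aS)-2,5,5,8a-tetramethyl-4a,5,6,7,8,8a-hexahydro-4H-chromene F3. Hydrolyse the enol ether (aq oxalic acid, THF) to 4-[(1S,2S)-2-hydroxy-2,6,6-trimethylcyclohexyl]butan-2-one F4. Dehydrate the equatorial tertiary alcohol with SOCl2/pyridine at −78 °C: only the axial methyl group offers an anti-periplanar hydrogen, so the exocyclic alkene dominates, and the endocyclic isomer is removed on AgNO3-silica. The sequence comes back to the route at 8.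

Step 7 (C-alkylation of the stabilised ylide by an unactivated iodide). The alkylation may be too slow, or the resulting branched ylide too unreactive toward the lactol in step 8. The fallback sets out from 11 and uses 6. Alkylate sodium triethyl phosphonoacetate with 11 (NaH, DMF, 60 °C) to ethyl 2-(diethoxyphosphoryl)-4-[(1S)-2,2-dimethyl-6-methylidenecyclohexyl]butanoate F5. Run a Horner–Wadsworth–Emmons reaction of F5 with lactol 6 (NaH 2.1 equiv, THF, 0 °C → rt, quenched cold). This gives the same hydroxy enoate, E major, with the Z isomer removed by chromatography. The sequence comes back to the route at 16.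

**Further compounds**
F1 | step 2 | (4E,8E)-5,9,13-trimethyltetradeca-4,8,12-trien-1-ol (bishomofarnesol) | CC(C)=CCC/C(C)=C/CC/C(C)=C/CCCO
F2 | step 2 | (4aR,6aS,10aS,10bR)-4a,7,7,10a-tetramethyldodecahydro-1H-benzo[f]chromene (8α,13-epoxy-14,15,16-trinorlabdane) | C1CC[C@@H]2[C@@]3(C)CCCC(C)(C)[C@@H]3CC[C@@]2(C)O1
F3 | step 4 | (4aS,8aS)-2,5,5,8a-tetramethyl-4a,5,6,7,8,8a-hexahydro-4H-chromene | CC1=CC[C@H]2C(C)(C)CCC[C@]2(C)O1
F4 | step 4 | 4-[(1S,2S)-2-hydroxy-2,6,6-trimethylcyclohexyl]butan-2-one | CC(=O)CC[C@H]1C(C)(C)CCC[C@]1(C)O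
F5 | step 7 | ethyl 2-(diethoxyphosphoryl)-4-[(1S)-2,2-dimethyl-6-methylidenecyclohexyl]butanoate (both C2 epimers) | C=C1CCCC(C)(C)[C@@H]1CCC(C(=O)OCC)P(=O)(OCC)OCC
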